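Atom numbers used throughout: ring A is C1–C6 (C1 carries isopropyl), C7 is the lactone carbonyl, O8 the ring oxygen, C9 the ring methylene, C10=C11 the ring alkene, C12 the oxymethyl carbon on C4, C13 the carboxyl on C10. The left half carries the same numbers with a prime. TBS = tert-butyldimethylsilyl, TBDPS = tert-butyldiphenylsilyl.

## Analysis of the target

The target 37 is an ester between two halves built on the same carbon pattern. The right half is a cyclohexane (ring A, C1–C6) cis-fused along C5–C6 to a seven-membered unsaturated lactone (ring B: C5–C7(=O)–O8–C9–C10=C11–C6), with isopropyl on C1, a tertiary hydroxyl and the oxymethyl carbon C12 on C4, and the acid C13 on C10. The left half is a cyclohexene (C1′–C6′, alkene C4′=C5′, hydroxymethyl C12′ on C4′, isopropyl on C1′). Its C6′ carries an (E)-2-(hydroxymethyl)acrylate arm (C11′=C10′, hydroxymethyl C9′, carbonyl C13′), and this arm acylates the oxygen on C12. Ring A holds four stereocentres (1R, 4S, 5R, 6S): C7 and C11 are cis on C5 and C6, the C4 hydroxyl is cis to C7, and isopropyl on C1 is trans to C11. The left ring holds two (6′R, 1′S): the arm-bearing carbon has the same sense as C6, but isopropyl is cis to the arm, so C1′ is set opposite to C1. Ring B is the allylic ester of a 2-(acyloxymethyl)acrylic acid and is open to SN2 and SN2′ attack; the C4 hydroxyl is β to the C7 carbonyl (retro-aldol, dehydration), and C6–H and C6′–H are γ to acrylate carbonyls. The synthesis is hard because three primary allylic oxygens and two carboxyl carbons must be told apart, C1 and C1′ must be set in opposite senses, and two unrelated syntheses of the halves should be avoided. The strategy rests on one observation: the left ring is ring A without C7 and without the C4 oxygen, and both arms are the same C11=C10(C9)(C13) unit with C9 cis to the ring. One six-membered intermediate carrying C1–C6, C7, C12 and the arm can therefore feed both halves.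

## Retrosynthetic reasoning

End game. Target 37 is traced to 36 by removal of the two left-half silyl ethers, and 36 to lactone 34 through enal 35. C13 is raised to the acid last, because once C10 carries a carbonyl the C9–O8 bond becomes an activated allylic ester; after that point only oxidations and fluoride are used.

Ring B. The acyl–oxygen bond C7–O8 is cut, giving seco acid 32. Of the two hydroxymethyl groups on C10 only the one cis to C6 can reach C7 in a seven-membered ring, so the ring closure itself tells C9 from C13. Acid 32 comes from 29 by oxidation of the C7 carbinol (31) and removal of the arm silyl ethers.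

Union of the halves. The ester is cut at the alkyl–oxygen bond O–C12, not at the acyl–oxygen bond, which leads to carboxylic acid 27 and spiro-epoxide 28. In the forward direction the carboxylate opens the epoxide at its methylene carbon, which forms the ester and frees the tertiary C4 hydroxyl in one step, with no protecting group on C4. The union is placed before ring B exists, so no activated allylic ester competes for the carboxylate.

C1 of the right half. Epoxide 28 is traced to the unsaturated epoxy carbinol 17. The forward step is a hydroxyl-directed hydrogenation of C1=C2 from the face of the C7 carbinol, which puts isopropyl trans to the arm.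

Left acid. Acid 27 goes back through 26, 25 and 24 to 23 and 22: the arm diol is unveiled, one hydroxymethyl is oxidised to the (E)-enal and then to the acid, and the other is capped. The two hydroxymethyl groups on C10′ are geminal on an alkene, so oxidation of either gives the same constitution and only the alkene geometry has to be controlled.

Left ring. Alcohol 22 is traced to epoxy acid 20 by cutting C5–C7. In the forward direction the carboxyl carbon C7 is lost and the neighbouring epoxide opens, which creates the C4′=C5′ alkene and the C12′ hydroxyl together. Acid 20 comes from 19 by hydrogenation of C1=C2 from the open face, which sets C1′ opposite to C1, and 19 from 17 by oxidation. Compound 17 is thus the point where the halves part.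

C4. Epoxide 17 is traced to carbinol 16 and ester 15. The C7 hydroxyl directs epoxidation to the exocyclic alkene and to its own face, which sets C4 for the right half and gives the left half its leaving oxygen.

Key disconnection. In adduct 15 the bonds C3–C4 and C5–C6 are cut, giving triene 13 and allenic ester 14. The cut is made there because it builds ring A in one step, brings in C7 and C12 from 14 with an alkene at C4, and leaves C1=C2 as a handle for either C1 configuration. The two arm hydroxyls are carried as TBS ethers and not as a cyclic acetal. The silyl ethers are weaker Lewis bases toward a cationic boron catalyst, they come off without disturbing the TBDPS ethers installed later, and they screen the C10=C11 alkene in the two hydrogenations.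

Triene. Compound 13 is traced through diol 12 and alkylidene malonate 11 to dienal 9 and malonate 10, and 9 through 8 and 7 to ynoate 4 and vinyl reagent 5. The C1=C6 geometry is fixed by a syn addition across the alkyne of 4, which comes from alkyne 1 and chloroformate 2.

## Alternatives that were turned down

Alternative 1: Ring B is disconnected at C7–O8 and O8–C9 by oxygen insertion. Lactone A1 would come from the cis-fused β,γ-unsaturated bicyclic ketone A2, with C7 as a ring carbonyl between C5 and the allylic C9, by Baeyer–Villiger oxidation with the silyl peroxide A3 and a silyl triflate catalyst. In its favour, ring B is derived from a robust six-membered carbocycle, the non-acidic peroxide spares the trisubstituted alkene, the C4 oxygens are already masked, and no dilute lactonisation is needed. On that last point it is stronger than the chosen route. Against it, the secondary, branched C5 normally migrates in preference to a primary carbon, so the allylic character of C9 would have to override the usual order; failure puts oxygen between C7 and C5. A2 is also a β,γ-enone that conjugates easily. C13 is still a methyl group, so a two-level allylic C–H oxidation would be needed on the finished, sensitive lactone. The left half gains nothing from this chemistry and needs its own synthesis. The chosen route offers an unambiguous C7–O8 bond (the lactonisation of 32 can use only the cis hydroxymethyl), C13 at the alcohol level from triene 13 onward, and both halves from 17.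

Alternative 2: Ring A is disconnected at C4–C5. The cis-fused hydroxy lactone A4 would come from the α-bromo butyrolactone A5, which carries the tethered α-alkoxy ketone, by a Reformatsky-type cyclisation with samarium diiodide A6. In its favour, the samarium enolate adds to a chelated ketone, so the tertiary C4 hydroxyl and C5 are set together with a cis fusion in one dependable step. For this pair of centres it is stronger than the two steps used here (cycloaddition to 15, then directed epoxidation to 17). Against it, A4 contains a five-membered lactone: C9, C10 and C13 are missing, so the butyrolactone must be opened, homologated at C11 by two carbons with a defined trisubstituted alkene, and closed again. C1 and C6 must be set beforehand in an open chain by separate asymmetric steps. The left half has no C4–C5 bond of this kind to form, so it again needs an unrelated route. The chosen route carries all arm carbons from 13 and pays for the C4/C5 pair with one extra step.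

Alternative 3: The second ring is disconnected at C5–C7 and C6–C11. Octalone A7 would come from the chiral enone A8 and the silyloxy diene A9 by a Lewis-acid Diels–Alder reaction anti to isopropyl. In its favour, the absolute configuration comes from the enone, and one step sets C1, C5 and C6 with the trans C1/C6 relation and the cis fusion under substrate control. For the right half this is stronger than a catalyst-controlled cycloaddition followed by a directed hydrogenation. Against it, the new ring is a carbocycle in which C7 is bonded to C9, so O8 must still be inserted and the alkene moved from C9=C10 to C10=C11; this leads back to the migration problem of alternative 1. Cyclohexenones are sluggish dienophiles, and the mono-oxygenated diene is labile under Lewis acid. C4 must be converted from a ketone to the tertiary carbinol with C12, with open face selectivity, and C13 is again a methyl group. The anti addition gives only the trans C1/C6 relation, so the cis left half is out of reach. The chosen route gives both C1 configurations from the one alkene of 17 and has C9 and C13 at the right oxidation level from the start.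

Key step: step 8

Assumption: the (R)-configured oxazaborolidinium catalyst is taken to expose the face of 14 that leads to the (5R,6S) adduct 15; if the antipode forms, the (S)-catalyst is used with no other change.

## Route

Step 1
Reactants: 1 3-methylbut-1-yne; 2 ethyl chloroformate
Product: 4 ethyl 4-methylpent-2-ynoate, via lithium acetylide 3 (not isolated)
Conditions: n-BuLi, THF, −78 °C; then 2, −78 to 0 °C
Reagents that add atoms: none
Why: Deprotonation of the terminal alkyne and C-acylation of the lithium acetylide by the chloroformate (acetylide acylation); no stereocentre is involved.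

Step 2
Reactants: 4 ethyl 4-methylpent-2-ynoate; 5 vinylmagnesium bromide
Product: 7 ethyl (2E)-3-(propan-2-yl)penta-2,4-dienoate, via alkenylcuprate 6 (not isolated)
Conditions: CuBr·SMe2 (1.1 equiv), 5 (2.2 equiv), THF, −78 °C; then 4, −78 °C; aq. NH4Cl at −78 °C
Reagents that add atoms: none
Why: Syn carbocupration of the ynoate: vinyl and copper add to the same side, and protonation with retention places the vinyl group trans to the ester, which is the diene geometry needed later (C11 on the outside). The low temperature keeps the alkenylcuprate from equilibrating through its allenoate form.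

Step 3
Reactants: 7 ethyl (2E)-3-(propan-2-yl)penta-2,4-dienoate
Product: 8 (2E)-3-(propan-2-yl)penta-2,4-dien-1-ol
Conditions: i-Bu2AlH (2.2 equiv), CH2Cl2, −78 °C
Reagents that add atoms: none
Why: 1,2-Reduction of a conjugated ester by an aluminium hydride in a non-coordinating solvent; the alkene geometry is not touched.

Step 4
Reactants: 8 (2E)-3-(propan-2-yl)penta-2,4-dien-1-ol
Product: 9 (2E)-3-(propan-2-yl)penta-2,4-dienal
Conditions: MnO2 (activated, excess), CH2Cl2, 20 °C
Reagents that add atoms: none
Why: Allylic oxidation of a primary allylic alcohol on MnO2; the neutral surface reaction avoids geometric isomerisation of the dienal.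

Step 5
Reactants: 9 (2E)-3-(propan-2-yl)penta-2,4-dienal; 10 dimethyl malonate
Product: 11 dimethyl 2-[(2E)-3-(propan-2-yl)penta-2,4-dien-1-ylidene]propanedioate
Conditions: TiCl4, pyridine, THF, 0 to 20 °C
Reagents that add atoms: none
Why: Knoevenagel condensation through the titanium enolate of the malonate, run without an amine catalyst that could scramble the C1=C6 geometry through a dienamine. The new alkene carries two identical ester groups and raises no geometric question.

Step 6
Reactants: 11 dimethyl 2-[(2E)-3-(propan-2-yl)penta-2,4-dien-1-ylidene]propanedioate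
Product: 12 2-[(2E)-3-(propan-2-yl)penta-2,4-dien-1-ylidene]propane-1,3-diol
Conditions: i-Bu2AlH (5 equiv), toluene/CH2Cl2, −78 to −20 °C
Reagents that add atoms: none
Why: Twofold 1,2-reduction of an alkylidene malonate to the 2-alkylidenepropane-1,3-diol; aluminium binds the carbonyl oxygen and delivers hydride to carbon and not to the polyene terminus.

Step 7
Reactants: 12 2-[(2E)-3-(propan-2-yl)penta-2,4-dien-1-ylidene]propane-1,3-diol
Product: 13 bis-TBS ether of 12 (triene)
Conditions: TBSCl (2.4 equiv), imidazole, DMF, 0 to 20 °C
Reagents that add atoms: tert-butyldimethylsilyl chloride, CC(C)(C)[Si](C)(C)Cl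
Why: Silyl ether formation on two primary alcohols under base only, which spares the acid-sensitive triene.

Step 8
Reactants: 13 bis-TBS triene; 14 ethyl buta-2,3-dienoate
Product: 15 ethyl (1R,2S)-2-{3-(TBS-oxy)-2-[(TBS-oxy)methyl]prop-1-en-1-yl}-6-methylidene-3-(propan-2-yl)cyclohex-3-ene-1-carboxylate (C7 ester and C11 arm cis on C5 and C6)
Conditions: (R)-3,3-diphenyl-1-(2-methylphenyl)tetrahydro-1H,3H-pyrrolo[1,2-c][1,3,2]oxazaborole (20 mol %) protonated with (CF3SO2)2NH (17 mol %), CH2Cl2, −78 to −40 °C
Reagents that add atoms: none
Why: The reaction is a concerted, asynchronous, suprafacial [4+2] cycloaddition between the s-cis terminal diene C3=C2–C1=C6 of 13 and the ester-conjugated C4=C5 bond of 14, whose carbonyl is bound to the cationic boron; the second allene π bond is orthogonal and stays as the exocyclic C4 methylene. The closest known reaction types are Lewis-acid-promoted Diels–Alder reactions of allenic esters across the α,β bond and oxazaborolidinium-catalysed enantioselective Diels–Alder reactions of acrylate esters. Ring A closes in an intermolecular cycloaddition mode, C3–C4 and C5–C6 forming together. The relative configuration of C5 and C6 follows from the endo transition state (ester under the diene) and the E-placed C6 substituent, which puts C7 and C11 cis. The absolute configuration is set by the catalyst: the ester binds boron anti to the ethoxy group, one face of C4=C5 is covered by an aryl group of the catalyst, and the diene adds to the open face. The regiochemistry needed (C5 to C6) is secured by the conjugating alkenyl group on C6, which makes C3 the diene terminus with the largest HOMO coefficient and pairs it with the β-carbon C4, against the weaker opposing effect of the 2-isopropyl group. Site selectivity follows because only the terminal diene can reach s-cis (the inner diene ends in the fully substituted C10) and only the conjugated allene bond is activated. Low temperature and the absence of free acid or base keep the doubly activated C5–H from epimerising and the exocyclic alkene from moving into conjugation.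

Step 9
Reactants: 15 cycloadduct ester
Product: 16 [(1R,2S)-2-{3-(TBS-oxy)-2-[(TBS-oxy)methyl]prop-1-en-1-yl}-6-methylidene-3-(propan-2-yl)cyclohex-3-en-1-yl]methanol (C7 carbinol)
Conditions: i-Bu2AlH (2.5 equiv), CH2Cl2, −78 °C
Reagents that add atoms: none
Why: Hydride reduction of the ester to the primary alcohol; the non-basic, cold conditions leave the epimerisable C5 centre and the β,γ-alkene in place.

Step 10
Reactants: 16 C7 carbinol
Product: 17 spiro-epoxide of 16 at C4 (oxirane oxygen on the ring face of the C7 carbinol, C12 on the other face)
Conditions: VO(acac)2 (5 mol %), t-BuOOH (1.5 equiv), CH2Cl2, 0 to 20 °C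
Reagents that add atoms: tert-butyl hydroperoxide, CC(C)(C)OO
Why: Hydroxyl-directed epoxidation: the vanadium alkoxide of the C7 carbinol carries the peroxide to the homoallylic exocyclic alkene on the face of ring A that bears C7, which sets C4 with its oxygen cis to C7. The two trisubstituted alkenes lie one atom further from the hydroxyl, and C10=C11 is also deactivated by its two allylic oxygens.

Step 11
Reactants: 17 epoxy carbinol
Product: 19 epoxy acid (C7 = CO2H), via epoxy aldehyde 18 (not isolated)
Conditions: 2,2,6,6-tetramethylpiperidin-1-oxyl (20 mol %), PhI(OAc)2 (2.5 equiv), MeCN/aq. phosphate buffer pH 7, 0 to 20 °C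
Reagents that add atoms: water, O
Why: Oxoammonium-mediated oxidation takes the primary alcohol through the aldehyde hydrate to the acid at neutral pH, which spares the spiro-epoxide, the silyl ethers and the alkenes.

Step 12
Reactants: 19 epoxy acid
Product: 20 1,2-dihydro derivative of 19 with C1–H on the face opposite to C11 (isopropyl cis to the arm)
Conditions: H2 (3 bar), 5% Rh/Al2O3, EtOAc, 20 °C
Reagents that add atoms: none
Why: Heterogeneous syn hydrogenation under steric approach control: the pseudo-axial C6 arm and the C7 carboxyl cover one face of C1=C2, so both hydrogens arrive from the other face and isopropyl ends cis to the arm, as needed for C1′. Rhodium on alumina is chosen because it does not isomerise the alkene toward C6 or hydrogenolyse the epoxide and allylic C–O bonds, and C10=C11 is screened by its two silyloxymethyl groups.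

Step 13
Reactants: 20 saturated epoxy acid
Product: 22 [(3R,4S)-3-{3-(TBS-oxy)-2-[(TBS-oxy)methyl]prop-1-en-1-yl}-4-(propan-2-yl)cyclohex-1-en-1-yl]methanol, via thiohydroxamate ester 21 (not isolated)
Conditions: 2-mercaptopyridine N-oxide, dicyclohexylcarbodiimide, 4-(dimethylamino)pyridine (cat.), CH2Cl2, 0 °C, dark; then t-BuSH (10 equiv), visible light, 20 °C
Reagents that add atoms: none
Why: Proposed new method: under light the thiohydroxamate ester 21 gives an acyloxy radical that loses the C7 carboxyl carbon, and the resulting secondary C5 radical is an oxiranylcarbinyl radical that opens the adjacent C4–O bond much faster than it can take up hydrogen, forming the C4′=C5′ alkene and a primary alkoxy radical. That radical abstracts hydrogen from t-BuSH, and the thiyl radical carries the chain. The closest known reaction types are the reductive Barton decarboxylation and the radical opening of epoxides next to a carbon radical generated from thiocarbonyl derivatives of epoxy alcohols.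

Step 14
Reactants: 22 allylic alcohol
Product: 23 C12′ TBDPS ether of 22
Conditions: TBDPSCl, imidazole, DMF, 20 °C
Reagents that add atoms: tert-butyldiphenylsilyl chloride, CC(C)(C)[Si](Cl)(c1ccccc1)c1ccccc1
Why: Silyl ether formation on the primary allylic alcohol; the TBDPS ether is chosen because it outlasts the acid that removes the TBS ethers.

Step 15
Reactants: 23 tris-silyl ether
Product: 24 arm diol (C9′ and C13′ hydroxyls free, C12′ TBDPS ether kept)
Conditions: camphor-10-sulfonic acid (10 mol %), MeOH/CH2Cl2, 0 °C
Reagents that add atoms: none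
Why: Acid-catalysed methanolysis of the two primary TBS ethers; the TBDPS ether is far more stable to acid, and no acid-labile epoxide is left at this stage.

Step 16
Reactants: 24 arm diol
Product: 25 (E)-enal (C13′ aldehyde trans to C6′, C9′ hydroxymethyl cis to C6′)
Conditions: MnO2 (activated), CH2Cl2, 20 °C
Reagents that add atoms: none
Why: Allylic oxidation on MnO2, which should stop at the mono-aldehyde because the remaining hydroxymethyl then sits on an electron-poor alkene. The less hindered hydroxymethyl, trans to the ring, is expected to react first and gives the E enal directly; the two possible products differ only in alkene geometry, and the E isomer with the formyl group away from the ring is also the more stable one.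

Step 17
Reactants: 25 hydroxy enal
Product: 26 C9′ TBDPS ether of 25
Conditions: TBDPSCl, imidazole, CH2Cl2, 0 to 20 °C
Reagents that add atoms: tert-butyldiphenylsilyl chloride, CC(C)(C)[Si](Cl)(c1ccccc1)c1ccccc1
Why: Silyl ether formation under mild base, which the enal tolerates; it removes the last free hydroxyl of the left half before the union and the later lactonisation.

Step 18
Reactants: 26 bis-TBDPS enal
Product: 27 (2E)-2-[(TBDPS-oxy)methyl]-3-[(1R,6S)-3-[(TBDPS-oxy)methyl]-6-(propan-2-yl)cyclohex-2-en-1-yl]prop-2-enoic acid
Conditions: NaClO2, NaH2PO4, 2-methylbut-2-ene (excess), t-BuOH/H2O, 0 to 20 °C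
Reagents that add atoms: sodium chlorite, [Na+].[O-]Cl=O
Why: Pinnick oxidation of the enal to the acid without change of alkene geometry; the alkene scavenger takes up the hypochlorite before it can reach the ring alkene.

Step 19
Reactants: 17 epoxy carbinol
Product: 28 1,2-dihydro derivative of 17 with C1–H on the face of C7 and C11 (isopropyl trans to the arm)
Conditions: [Ir(cod)(PCy3)(py)]PF6 (5 mol %), H2 (1 atm), CH2Cl2, 0 °C
Reagents that add atoms: none
Why: Hydroxyl-directed homogeneous hydrogenation: the cationic iridium centre is held by the C7 hydroxyl and adds hydrogen to C1=C2 from the face that carries C7, against the steric bias, which sets C1 with isopropyl trans to C11. Low loading and a stop after one equivalent of H2 are meant to spare C10=C11, which is screened by its two silyloxymethyl groups and deactivated by its allylic oxygens.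

Step 20
Reactants: 28 saturated epoxy carbinol; 27 left-half acid
Product: 29 hydroxy ester (C12–O acylated by 27, tertiary C4 hydroxyl and C7 carbinol free)
Conditions: 27 (1.2 equiv), Cs2CO3 (0.3 equiv), DMF, 70 °C
Reagents that add atoms: none
Why: Epoxide opening by a carboxylate in an SN2 reaction at the methylene carbon C12 of the 2,2-disubstituted epoxide, with C4 untouched and the tertiary alkoxide reprotonated by the remaining acid. The step is run before ring B exists, so no allylic ester competes as an electrophile.

Step 21
Reactants: 29 hydroxy ester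
Product: 31 C7 carboxylic acid of 29, via hydroxy aldehyde 30 (not isolated)
Conditions: 2,2,6,6-tetramethylpiperidin-1-oxyl (20 mol %), PhI(OAc)2 (2.5 equiv), MeCN/aq. phosphate buffer pH 7, 0 to 20 °C
Reagents that add atoms: water, O
Why: Oxoammonium oxidation selects the primary C7 carbinol over the tertiary C4 hydroxyl, and the neutral medium keeps the β-hydroxy aldehyde from retro-aldol cleavage or epimerisation at C5.

Step 22
Reactants: 31 acid
Product: 32 seco acid (C9 and C13 hydroxyls free, both TBDPS ethers kept)
Conditions: camphor-10-sulfonic acid (10 mol %), MeOH/CH2Cl2, 0 °C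
Reagents that add atoms: none
Why: Selective acid-catalysed methanolysis of the two primary TBS ethers in the presence of the TBDPS ethers; the ester linkage and the tertiary alcohol are stable under these conditions.

Step 23
Reactants: 32 seco acid
Product: 34 seven-membered lactone (C7–O8–C9 closed, C13 hydroxyl free), via mixed anhydride 33 (not isolated)
Conditions: 2,4,6-trichlorobenzoyl chloride, Et3N, THF, 20 °C; then 4-(dimethylamino)pyridine, toluene (2 mM), 20 to 50 °C
Reagents that add atoms: none
Why: Yamaguchi lactonisation: only the hydroxymethyl cis to C6 can reach the activated C7 carbonyl in a seven-membered ring, so the ring closure distinguishes C9 from C13. High dilution suppresses esterification between molecules, and the hindered tertiary C4 hydroxyl is a poor competitor.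

Step 24
Reactants: 34 hydroxy lactone
Product: 35 lactone enal (C13 = CHO)
Conditions: MnO2 (activated), CH2Cl2, 20 °C
Reagents that add atoms: none
Why: Allylic oxidation of the only free primary allylic alcohol on MnO2; the tertiary alcohol and the silyl ethers do not react, and the alkene geometry is locked by ring B.

Step 25
Reactants: 35 lactone enal
Product: 36 lactone acid (C13 = CO2H, both TBDPS ethers in place)
Conditions: NaClO2, NaH2PO4, 2-methylbut-2-ene (excess), t-BuOH/H2O, 0 °C
Reagents that add atoms: sodium chlorite, [Na+].[O-]Cl=O
Why: Pinnick oxidation under weakly acidic buffer, which the activated allylic lactone and the β-hydroxy carbonyl unit tolerate.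

Step 26
Reactants: 36 bis-TBDPS ether
Product: 37 target, (5aS,6R,9S,9aR)-9-hydroxy-9-({[(2E)-2-(hydroxymethyl)-3-[(1R,6S)-3-(hydroxymethyl)-6-(propan-2-yl)cyclohex-2-en-1-yl]prop-2-enoyl]oxy}methyl)-1-oxo-6-(propan-2-yl)-1,3,5a,6,7,8,9,9a-octahydro-2-benzoxepine-4-carboxylic acid
Conditions: HF·pyridine, pyridine, THF, 0 to 20 °C
Reagents that add atoms: none
Why: Fluoride-mediated cleavage of the two primary silyl ethers under buffered, non-basic conditions, which avoids nucleophilic attack on the allylic lactone and acyl migration.

## Compound list

1 | 3-methylbut-1-yne | CC(C)C#C | starting material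
2 | ethyl chloroformate | CCOC(=O)Cl | starting material
3 | lithium 3-methylbut-1-yn-1-ide | [Li]C#CC(C)C | intermediate
4 | ethyl 4-methylpent-2-ynoate | CCOC(=O)C#CC(C)C | intermediate
5 | vinylmagnesium bromide | C=C[Mg]Br | starting material
6 | bromomagnesium [(1Z)-1-(ethoxycarbonyl)-2-(propan-2-yl)buta-1,3-dien-1-yl](vinyl)cuprate | C=C[Cu-]/C(C(=O)OCC)=C(\C=C)C(C)C.[Mg+]Br | intermediate
7 | ethyl (2E)-3-(propan-2-yl)penta-2,4-dienoate | C=C/C(=C/C(=O)OCC)C(C)C | intermediate
8 | (2E)-3-(propan-2-yl)penta-2,4-dien-1-ol | C=C/C(=C/CO)C(C)C | intermediate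
9 | (2E)-3-(propan-2-yl)penta-2,4-dienal | C=C/C(=C/C=O)C(C)C | intermediate
10 | dimethyl malonate | COC(=O)CC(=O)OC | starting material
11 | dimethyl 2-[(2E)-3-(propan-2-yl)penta-2,4-dien-1-ylidene]propanedioate | C=C/C(=C/C=C(C(=O)OC)C(=O)OC)C(C)C | intermediate
12 | 2-[(2E)-3-(propan-2-yl)penta-2,4-dien-1-ylidene]propane-1,3-diol | C=C/C(=C/C=C(CO)CO)C(C)C | intermediate
13 | bis-TBS ether of 12 (triene) | C=C/C(=C/C=C(CO[Si](C)(C)C(C)(C)C)CO[Si](C)(C)C(C)(C)C)C(C)C | intermediate
14 | ethyl buta-2,3-dienoate | C=C=CC(=O)OCC | starting material
15 | ethyl (1R,2S)-2-{3-(TBS-oxy)-2-[(TBS-oxy)methyl]prop-1-en-1-yl}-6-methylidene-3-(propan-2-yl)cyclohex-3-ene-1-carboxylate | CC(C)C1=CCC(=C)[C@H](C(=O)OCC)[C@@H]1C=C(CO[Si](C)(C)C(C)(C)C)CO[Si](C)(C)C(C)(C)C | intermediate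
16 | C7 carbinol of 15 | CC(C)C1=CCC(=C)[C@H](CO)[C@@H]1C=C(CO[Si](C)(C)C(C)(C)C)CO[Si](C)(C)C(C)(C)C | intermediate
17 | C4 spiro-epoxide of 16, oxirane oxygen cis to C7 | CC(C)C1=CC[C@@]2(CO2)[C@H](CO)[C@@H]1C=C(CO[Si](C)(C)C(C)(C)C)CO[Si](C)(C)C(C)(C)C | intermediate
18 | epoxy aldehyde (C7 = CHO) | CC(C)C1=CC[C@@]2(CO2)[C@H](C=O)[C@@H]1C=C(CO[Si](C)(C)C(C)(C)C)CO[Si](C)(C)C(C)(C)C | intermediate
19 | epoxy acid (C7 = CO2H) | CC(C)C1=CC[C@@]2(CO2)[C@H](C(=O)O)[C@@H]1C=C(CO[Si](C)(C)C(C)(C)C)CO[Si](C)(C)C(C)(C)C | intermediate
20 | saturated epoxy acid, isopropyl cis to the C6 arm | CC(C)[C@@H]1CC[C@@]2(CO2)[C@H](C(=O)O)[C@@H]1C=C(CO[Si](C)(C)C(C)(C)C)CO[Si](C)(C)C(C)(C)C | intermediate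
21 | O-acyl thiohydroxamate (2-thioxopyridin-1-yl ester) of 20 | CC(C)[C@@H]1CC[C@@]2(CO2)[C@H](C(=O)ON3C=CC=CC3=S)[C@@H]1C=C(CO[Si](C)(C)C(C)(C)C)CO[Si](C)(C)C(C)(C)C | intermediate
22 | [(3R,4S)-3-{3-(TBS-oxy)-2-[(TBS-oxy)methyl]prop-1-en-1-yl}-4-(propan-2-yl)cyclohex-1-en-1-yl]methanol | CC(C)[C@@H]1CCC(CO)=C[C@@H]1C=C(CO[Si](C)(C)C(C)(C)C)CO[Si](C)(C)C(C)(C)C | intermediate
23 | C12′ TBDPS ether of 22 | CC(C)[C@@H]1CCC(CO[Si](c2ccccc2)(c2ccccc2)C(C)(C)C)=C[C@@H]1C=C(CO[Si](C)(C)C(C)(C)C)CO[Si](C)(C)C(C)(C)C | intermediate
24 | arm diol (C12′ TBDPS ether) | CC(C)[C@@H]1CCC(CO[Si](c2ccccc2)(c2ccccc2)C(C)(C)C)=C[C@@H]1C=C(CO)CO | intermediate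
25 | (E)-2-(hydroxymethyl) enal of the left half | CC(C)[C@@H]1CCC(CO[Si](c2ccccc2)(c2ccccc2)C(C)(C)C)=C[C@@H]1/C=C(\CO)C=O | intermediate
26 | bis-TBDPS (E)-enal | CC(C)[C@@H]1CCC(CO[Si](c2ccccc2)(c2ccccc2)C(C)(C)C)=C[C@@H]1/C=C(\CO[Si](c2ccccc2)(c2ccccc2)C(C)(C)C)C=O | intermediate
27 | (2E)-2-[(TBDPS-oxy)methyl]-3-[(1R,6S)-3-[(TBDPS-oxy)methyl]-6-(propan-2-yl)cyclohex-2-en-1-yl]prop-2-enoic acid | CC(C)[C@@H]1CCC(CO[Si](c2ccccc2)(c2ccccc2)C(C)(C)C)=C[C@@H]1/C=C(\CO[Si](c2ccccc2)(c2ccccc2)C(C)(C)C)C(=O)O | intermediate
28 | saturated epoxy carbinol, isopropyl trans to the C6 arm | CC(C)[C@H]1CC[C@@]2(CO2)[C@H](CO)[C@@H]1C=C(CO[Si](C)(C)C(C)(C)C)CO[Si](C)(C)C(C)(C)C | intermediate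
29 | union product: C12 ester of 27, C4 tertiary hydroxyl, C7 carbinol | CC(C)[C@H]1CC[C@@](O)(COC(=O)/C(=C/[C@H]2C=C(CO[Si](c3ccccc3)(c3ccccc3)C(C)(C)C)CC[C@H]2C(C)C)CO[Si](c2ccccc2)(c2ccccc2)C(C)(C)C)[C@H](CO)[C@@H]1C=C(CO[Si](C)(C)C(C)(C)C)CO[Si](C)(C)C(C)(C)C | intermediate
30 | C7 aldehyde of 29 | CC(C)[C@H]1CC[C@@](O)(COC(=O)/C(=C/[C@H]2C=C(CO[Si](c3ccccc3)(c3ccccc3)C(C)(C)C)CC[C@H]2C(C)C)CO[Si](c2ccccc2)(c2ccccc2)C(C)(C)C)[C@H](C=O)[C@@H]1C=C(CO[Si](C)(C)C(C)(C)C)CO[Si](C)(C)C(C)(C)C | intermediate
31 | C7 acid of 29 | CC(C)[C@H]1CC[C@@](O)(COC(=O)/C(=C/[C@H]2C=C(CO[Si](c3ccccc3)(c3ccccc3)C(C)(C)C)CC[C@H]2C(C)C)CO[Si](c2ccccc2)(c2ccccc2)C(C)(C)C)[C@H](C(=O)O)[C@@H]1C=C(CO[Si](C)(C)C(C)(C)C)CO[Si](C)(C)C(C)(C)C | intermediate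
32 | seco acid with free C9 and C13 hydroxyls | CC(C)[C@H]1CC[C@@](O)(COC(=O)/C(=C/[C@H]2C=C(CO[Si](c3ccccc3)(c3ccccc3)C(C)(C)C)CC[C@H]2C(C)C)CO[Si](c2ccccc2)(c2ccccc2)C(C)(C)C)[C@H](C(=O)O)[C@@H]1C=C(CO)CO | intermediate
33 | mixed 2,4,6-trichlorobenzoic anhydride of 32 | CC(C)[C@H]1CC[C@@](O)(COC(=O)/C(=C/[C@H]2C=C(CO[Si](c3ccccc3)(c3ccccc3)C(C)(C)C)CC[C@H]2C(C)C)CO[Si](c2ccccc2)(c2ccccc2)C(C)(C)C)[C@H](C(=O)OC(=O)c2c(Cl)cc(Cl)cc2Cl)[C@@H]1C=C(CO)CO | intermediate
34 | seven-membered lactone with C13 hydroxymethyl | CC(C)[C@H]1CC[C@@](O)(COC(=O)/C(=C/[C@H]2C=C(CO[Si](c3ccccc3)(c3ccccc3)C(C)(C)C)CC[C@H]2C(C)C)CO[Si](c2ccccc2)(c2ccccc2)C(C)(C)C)[C@@H]2C(=O)OCC(CO)=C[C@H]12 | intermediate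
35 | lactone enal (C13 = CHO) | CC(C)[C@H]1CC[C@@](O)(COC(=O)/C(=C/[C@H]2C=C(CO[Si](c3ccccc3)(c3ccccc3)C(C)(C)C)CC[C@H]2C(C)C)CO[Si](c2ccccc2)(c2ccccc2)C(C)(C)C)[C@@H]2C(=O)OCC(C=O)=C[C@H]12 | intermediate
36 | bis-TBDPS ether of the target | CC(C)[C@H]1CC[C@@](O)(COC(=O)/C(=C/[C@H]2C=C(CO[Si](c3ccccc3)(c3ccccc3)C(C)(C)C)CC[C@H]2C(C)C)CO[Si](c2ccccc2)(c2ccccc2)C(C)(C)C)[C@@H]2C(=O)OCC(C(=O)O)=C[C@H]12 | intermediate
37 | CNP0361406.10 | CC(C)[C@H]1CC[C@@](O)(COC(=O)/C(=C/[C@H]2C=C(CO)CC[C@H]2C(C)C)CO)[C@@H]2C(=O)OCC(C(=O)O)=C[C@H]12 | target

## Step count and least certain steps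

Total: 26 steps. Longest linear sequence: 25 steps (steps 1–18, then 20–26); step 19 runs in parallel from the shared intermediate 17.

Step 13 (labelled step). The alkoxy radical formed after ring opening may react on before it is reduced, by hydrogen abstraction from C2′–H or by capture at the thiocarbonyl group, and the epoxy acid may decompose during activation. The fallback uses known ionic chemistry and sets out from 20. Cesium acetate in DMF (CsOAc in excess, 80 °C) opens the epoxide at C12 to the hydroxy acetate acid F1. Benzenesulfonyl chloride in pyridine closes the cis β-hydroxy acid to the β-lactone F2. Heating in toluene expels the carboxyl carbon in a syn fashion and gives the allylic acetate F3. K2CO3 in MeOH removes the acetate and returns the route to 22.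

Step 8 (key step). Three things may fail: regiocontrol may erode because the isopropyl group pulls the other way; the exo approach or weak face discrimination on this untested triene may lower the selectivity; and the strong Lewis acid may shift the exocyclic alkene into conjugation or oligomerise the triene. The fallback gives up catalyst control and sets out from 13 and 14. Cycloaddition promoted by EtAlCl2 in CH2Cl2 gives the racemic cis adduct F4, and i-Bu2AlH reduces it to the racemic carbinol F5. Esterification with (S)-2-methoxy-2-phenylacetic acid (dicyclohexylcarbodiimide, 4-(dimethylamino)pyridine) and chromatographic separation of the two diastereomers gives the mandelate F6 of the required enantiomer. K2CO3 in MeOH returns the route to 16.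

Step 19. The C7 hydroxyl is equally distant from the arm alkene C10=C11, so the arm alkene may also be hydrogenated, and direction by a bishomoallylic primary hydroxyl may be weak. The fallback moves the hydrogenation behind the union and changes the directing group. It sets out from 17 and 27: opening of the epoxide under the conditions of step 20 gives the unsaturated hydroxy ester F7. Its tertiary C4 hydroxyl is homoallylic to C1=C2 and on the required face. It directs [Rh(nbd)(dppb)]BF4 under H2 pressure, a catalyst that turns over trisubstituted alkenes only when a hydroxyl holds them. This returns the route to 29.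

Step 12. The arm alkene may be reduced on the metal surface, hydrogen may be delivered from the wrong face if the carboxyl group anchors the substrate, and the epoxide may be opened by hydrogenolysis.

Step 6. Hydride may add in a conjugate sense along the doubly activated polyene, or the alkylidene malonate may be over-reduced. The fallback avoids the malonate and sets out from 8. PBr3 gives the dienyl bromide F8 and PPh3 the phosphonium salt F9. Its ylide (NaN(SiMe3)2, THF, −78 °C) is condensed in a Wittig reaction with commercially available 1,3-bis(tert-butyldimethylsilyloxy)propan-2-one. The new alkene has two identical substituents, so the reaction returns the route directly to 13; the C1=C6 geometry of the allylic ylide would have to be watched.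

## Further compounds

F1 | step 13 | hydroxy acetate acid (C4 hydroxyl, C12 acetate, C7 acid) | CC(C)[C@@H]1CC[C@@](O)(COC(C)=O)[C@H](C(=O)O)[C@@H]1C=C(CO[Si](C)(C)C(C)(C)C)CO[Si](C)(C)C(C)(C)C
F2 | step 13 | cis-fused β-lactone between C7 and the C4 oxygen | CC(C)[C@@H]1CC[C@]2(COC(C)=O)OC(=O)[C@@H]2[C@@H]1C=C(CO[Si](C)(C)C(C)(C)C)CO[Si](C)(C)C(C)(C)C
F3 | step 13 | allylic acetate of 22 | CC(C)[C@@H]1CCC(COC(C)=O)=C[C@@H]1C=C(CO[Si](C)(C)C(C)(C)C)CO[Si](C)(C)C(C)(C)C
F4 | step 8 | racemic cis adduct (15 and its enantiomer) | CC(C)C1=CCC(=C)[C@H](C(=O)OCC)[C@@H]1C=C(CO[Si](C)(C)C(C)(C)C)CO[Si](C)(C)C(C)(C)C.CC(C)C1=CCC(=C)[C@@H](C(=O)OCC)[C@H]1C=C(CO[Si](C)(C)C(C)(C)C)CO[Si](C)(C)C(C)(C)C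
F5 | step 8 | racemic carbinol (16 and its enantiomer) | CC(C)C1=CCC(=C)[C@H](CO)[C@@H]1C=C(CO[Si](C)(C)C(C)(C)C)CO[Si](C)(C)C(C)(C)C.CC(C)C1=CCC(=C)[C@@H](CO)[C@H]1C=C(CO[Si](C)(C)C(C)(C)C)CO[Si](C)(C)C(C)(C)C
F6 | step 8 | (S)-2-methoxy-2-phenylacetate of 16 | CC(C)C1=CCC(=C)[C@H](COC(=O)[C@@H](OC)c2ccccc2)[C@@H]1C=C(CO[Si](C)(C)C(C)(C)C)CO[Si](C)(C)C(C)(C)C
F7 | step 19 | unsaturated hydroxy ester (29 with C1=C2 in place) | CC(C)C1=CC[C@@](O)(COC(=O)/C(=C/[C@H]2C=C(CO[Si](c3ccccc3)(c3ccccc3)C(C)(C)C)CC[C@H]2C(C)C)CO[Si](c2ccccc2)(c2ccccc2)C(C)(C)C)[C@H](CO)[C@@H]1C=C(CO[Si](C)(C)C(C)(C)C)CO[Si](C)(C)C(C)(C)C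
F8 | step 6 | (2E)-1-bromo-3-(propan-2-yl)penta-2,4-diene | C=C/C(=C/CBr)C(C)C
F9 | step 6 | [(2E)-3-(propan-2-yl)penta-2,4-dien-1-yl]triphenylphosphonium bromide | C=C/C(=C/C[P+](c1ccccc1)(c1ccccc1)c1ccccc1)C(C)C.[Br-]
A1 | alternative 1 | seven-membered lactone acetonide | CC(C)[C@H]1CC[C@@]3(COC(C)(C)O3)[C@@H]2C(=O)OCC(C)=C[C@H]12
A2 | alternative 1 | cis-fused β,γ-unsaturated bicyclic ketone | CC(C)[C@H]1CC[C@@]3(COC(C)(C)O3)[C@@H]2C(=O)CC(C)=C[C@H]12
A3 | alternative 1 | bis(trimethylsilyl) peroxide | C[Si](C)(C)OO[Si](C)(C)C
A4 | alternative 2 | cis-fused hydroxy bicyclic butyrolactone | CC(C)[C@H]1CC[C@@](O)(COCc3ccc(OC)cc3)[C@@H]2C(=O)OC[C@H]12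
A5 | alternative 2 | α-bromo butyrolactone with tethered α-alkoxy ketone | CC(C)[C@@H](CCC(=O)COCc1ccc(OC)cc1)[C@H]1COC(=O)C1Br
A6 | alternative 2 | samarium diiodide | I[Sm]I
A7 | alternative 3 | cis-fused silyloxy octalone | CC(C)[C@H]1CCC(=O)[C@@H]2[C@H](O[Si](C)(C)C(C)(C)C)C=C(C)C[C@H]12
A8 | alternative 3 | (R)-4-(propan-2-yl)cyclohex-2-en-1-one | CC(C)[C@H]1CCC(=O)C=C1
A9 | alternative 3 | (E)-1-(tert-butyldimethylsilyloxy)-3-methylbuta-1,3-diene | C=C(C)/C=C/O[Si](C)(C)C(C)(C)C
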